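## Analysis of the target

The target 16 is quercetin carrying hydrogen sulfate groups on both ring B oxygens (O3' and O4'), with the hydroxyls at C3, C5 and C7 free. Its flavonol skeleton consists of a phloroglucinol-type ring A, a 4-pyranone ring C fused to ring A at C4a–C8a with the carbonyl at C4 and an enolic hydroxyl at C3, and a catechol ring B attached at C2. There is no stereocentre and no stereogenic double bond, so all selectivity is positional: which of five oxygens carries sulfate, and whether ring C closes to the six-membered flavone or the five-membered aurone. The sensitive groups are the aryl sulfate monoesters (strongly acidic, hydrolysed under acid, insoluble in organic media), the 3-hydroxy-4-pyranone (oxidised in base under air) and the electron-rich ring A (open to electrophiles at C6 and C8). The main difficulty is placing two sulfates on neighbouring ring B oxygens and nowhere else, because late sulfation of a catechol is slow at the second oxygen and competes with three other hydroxyls. The plan rests on the position of C4: it lies between C4a of ring A and the C3–C2 unit that carries ring B, while O1 bridges C8a and C2. Ring C can therefore be built from an ortho-iodophenol (C4a–I, C8a–OH), carbon monoxide (C4) and an arylacetylene (C3≡C2–ring B), and ring B can carry both sulfates as neutral neopentyl diesters from the start.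

## Retrosynthetic reasoning

**16 back to 14 (the two O–CH2 bonds of the neopentyl esters).** The free acid 16 is the protonated form of its disodium salt 15, and 15 comes from the bis(neopentyl sulfate) 14. The cut is at O–CH2, not at S–OAr, so the forward step is a substitution at saturated carbon by a small anionic nucleophile. That leaves the aryl–O–S linkage and the three free hydroxyls alone. The charged, acid-labile groups then appear only in the last operation, and every earlier compound is neutral and can be purified on silica.

**14 back to 13 (the O–CH2Ph bonds at O5 and O7).** The ring A hydroxyls are carried as benzyl ethers because free phenols would not survive the oxygen-transfer step before this one. Hydrogenolysis is orthogonal to sulfate diesters. The forward step has to remove two benzyl groups without reducing the C2=C3 bond.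

**13 back to 11 (the C3–O bond).** The C3 hydroxyl is removed next, which gives flavone 11. A ring closure that uses a terminal alkyne delivers C3 as CH, and an oxygenated alkyne partner would not fit that chemistry. In the forward direction the C2=C3 bond, an enol ether through O1, takes an oxygen atom from an electrophilic dioxirane to give epoxide 12. Acid then opens 12 at C2 and restores the pyranone as flavonol 13.

**11 back to 2, 7 and 8 (C4a–C4, C4–C3 and O1–C2).** Ring C is taken apart completely. Cutting on both sides of C4 turns that carbon into carbon monoxide 8. Cutting O1–C2 leaves O1 as the phenol of iodophenol 2 and leaves C2–C3 as the triple bond of alkyne 7. The three pieces are simple, ring A needs only an iodine ortho to a hydroxyl, ring B brings the masked sulfates, and one operation forms three bonds and the ring. The forward reaction passes through ynone 9 and enaminone 10. It must insert 8 before the alkyne couples, and it must close at C2 and not at C3.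

**2 back to 1 (the C–I bond).** Phenol 1 has two equivalent positions ortho to the hydroxyl, and either becomes C4a. The forward iodination only has to prefer them over C4, which is flanked by two benzyloxy groups.

**7 back to 6, then to 5 and 4, then to 3 (the alkyne carbon and the S–O bonds).** The terminal alkyne carbon is added to aldehyde 6 by one-carbon homologation. The two ArO–S bonds of 6 are cut to give aldehyde 5 and two molecules of chlorosulfate 4, and 4 comes from alcohol 3. Sulfation at the stage of 5 is the point of the plan: the only hydroxyls present are the two that must be sulfated, so the selectivity problem of the target does not arise.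

## Alternatives that were turned down

**Alternative 1:** The disconnection cuts C4–C4a and O1–C2. Ring A comes from phloroglucinol A2. C2, C3, C4, ring B and the C3 oxygen come from the β-keto ester A3, ethyl 2-(benzyloxy)-3-(2,2-diphenyl-1,3-benzodioxol-5-yl)-3-oxopropanoate. The forward key step is a Mentzer pyranone synthesis: A2 and A3 are fused without solvent near 240 °C to give 3-(benzyloxy)-2-(2,2-diphenyl-1,3-benzodioxol-5-yl)-5,7-dihydroxy-4H-chromen-4-one A1.
- For it: A2 is symmetric, so ring A raises no positional question. The C3 oxygen is already in place, which saves the separate hydroxylation of the chosen route. No transition metal and no toxic gas are needed. On these three points it is stronger.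
- Against it: at that temperature a benzyl ether flanked by two carbonyl groups, in a melt with a very nucleophilic triphenol, can be expected to suffer benzyl transfer to ring A and retro-Claisen cleavage. No sulfate ester could be carried through. The sulfates must therefore go on after the ring is built. The 5- and 7-hydroxyls of A1 must be capped (the chelated 5-OH reluctantly), the ketal removed with acid (hydrogenolysis would also take the benzyl group), the catechol sulfated twice on neighbouring oxygens, and the rest unmasked.
- Comparison: at least five operations follow the key step, against three, and the defining selectivity problem returns. The chosen strategy gives up the built-in C3 oxygen and accepts a palladium step. In return it works below 100 °C and never has to tell the ring B oxygens from the others.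

**Alternative 2:** The disconnection cuts C8a–O1, C4–C4a and O1–C2. Ring A becomes an aryne, released from the silyl triflate A5, 3,5-bis(benzyloxy)-2-(trimethylsilyl)phenyl trifluoromethanesulfonate. The rest comes from the arylpropiolic acid A6, 3-[3,4-bis(methoxymethoxy)phenyl]prop-2-ynoic acid. In the forward step CsF triggers elimination from A5 and the carboxylate of A6 adds to the aryne. The aryl anion then attacks its own ester carbonyl, a net insertion into the C–O bond, and the phenoxide closes by oxa-Michael addition. The product is 5,7-bis(benzyloxy)-2-[3,4-bis(methoxymethoxy)phenyl]-4H-chromen-4-one A4.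
- For it: no CO, no pressure vessel and no palladium. The 5,7-pattern follows from the polarisation of a 3-alkoxyaryne, where the nucleophile adds at the carbon remote from the benzyloxy group. Ring A regiochemistry is thus fixed by mechanism in the key step, and on that point it is at least as strong as the chosen route.
- Against it: A5 needs several steps (ortho-halogenation, O-silylation, halogen–metal exchange with silyl shift, triflation) from phenol 1, which the chosen route iodinates once, and its halogenation raises the same ortho/para question. Arylpropiolic acids decarboxylate readily under basic fluoride conditions. No amine is present to steer the phenoxide–ynone away from 5-exo closure. Ring B arrives as MOM ethers, so C3 hydroxylation, protection of the new 3-OH, MOM removal and catechol bis-sulfation all follow.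
- Comparison: the sequence is longer before and after the key step. The chosen route offers a one-step ring A partner and sulfates installed before the ring is made.

**Alternative 3:** The disconnection cuts C3–C4 and O1–C2. Ring A with C4 is the salicylaldehyde A8, 2-hydroxy-4,6-bis(benzyloxy)benzaldehyde. C3, C2 and ring B come from the aroyl sulfoxonium ylide A9. In the forward step [Cp*RhCl2]2 (trivalent rhodium), activated by AgSbF6 with NaOAc, is directed by the phenol into the aldehyde C–H bond. The acyl rhodium species takes up the carbene carbon of A9 to give a 1,3-diketone, which cyclodehydrates to 5,7-bis(benzyloxy)-2-(2,2-diphenyl-1,3-benzodioxol-5-yl)-4H-chromen-4-one A7.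
- For it: A8 is available by a formylation that is inherently ortho to the hydroxyl, so ring A has no isomer problem. Both partners are bench-stable and no CO is used. A 1,3-diketone can only cyclodehydrate to the six-membered ring, so the flavone/aurone question does not exist. On these points it is stronger.
- Against it: rhodium and silver are costly. The aldehyde C–H is crowded by the benzyloxy group at C6. A7 is at the same oxidation level at C3 as flavone 11, so hydroxylation is still needed. Ring B arrives as a ketal, so late bis-sulfation with 3-OH protection returns.
- Comparison: the key step forms two bonds, against three, and at least six operations follow it, against three. The chosen strategy uses a cheaper catalyst and has the sulfates in place from the start.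

Key step: step 5

Assumption: the target is taken as the free bis(hydrogen sulfate) as drawn. It is made by protonating disodium salt 15, which is the practical storage form because aryl hydrogen sulfates hydrolyse slowly under their own acidity.

## Route

Step 1
Reactants: 1 3,5-bis(benzyloxy)phenol
Product: 2 3,5-bis(benzyloxy)-2-iodophenol
Conditions: NIS (1.0 equiv), CH2Cl2, −20 to 0 °C, dark
Reagents that add atoms: N-iodosuccinimide, O=C1CCC(=O)N1I
Why: Electrophilic aromatic iodination of a phloroglucinol-type ring; the two equivalent positions ortho to the free hydroxyl (each also para to a benzyloxy group) should be preferred on statistical and steric grounds over C4, which sits between two benzyloxy groups, and one equivalent of reagent at low temperature limits a second iodination.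

Step 2
Reactants: 3 neopentyl alcohol (2,2-dimethylpropan-1-ol)
Product: 4 neopentyl chlorosulfate (2,2-dimethylpropyl sulfurochloridate)
Conditions: SO2Cl2 (1.0 equiv), pyridine (1.0 equiv), Et2O, −78 °C to rt
Reagents that add atoms: sulfuryl chloride, O=S(=O)(Cl)Cl
Why: Chlorosulfonylation of a primary alcohol; one S–Cl bond of sulfuryl chloride is displaced with pyridine as acid scavenger, and low temperature with 1:1 stoichiometry stops at the chlorosulfate. The neopentyl group blocks the SN2 collapse to an alkyl chloride that unbranched alkyl chlorosulfates undergo.

Step 3
Reactants: 5 3,4-dihydroxybenzaldehyde; 4 neopentyl chlorosulfate (two equivalents are consumed, one per phenoxide; 2.5 equiv used)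
Product: 6 4-formyl-1,2-phenylene bis(neopentyl sulfate), the aldehyde with both catechol oxygens as –OSO2OCH2C(CH3)3
Conditions: NaH (2.3 equiv), THF/DMPU, 0 °C; the disodium salt is then added to 4 (2.5 equiv) in THF, −20 °C to rt
Reagents that add atoms: neopentyl chlorosulfate (the second equivalent of 4), CC(C)(C)COS(=O)(=O)Cl
Why: Sulfate diester formation by O-sulfonylation of each of the two sodium phenoxides with one molecule of the alkyl chlorosulfate, chloride leaving from sulfur. Chloride is a far better leaving group than neopentoxide, so sulfation of the second oxygen by excess 4 should outrun closure of the mono-sulfated phenoxide to a cyclic catechol sulfate, and inverse addition keeps that phenoxide short-lived. The non-enolisable aldehyde is untouched by NaH.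

Step 4
Reactants: 6 4-formyl-1,2-phenylene bis(neopentyl sulfate)
Product: 7 4-ethynyl-1,2-phenylene bis(neopentyl sulfate)
Conditions: dimethyl (1-diazo-2-oxopropyl)phosphonate (1.3 equiv), K2CO3 (2 equiv), MeOH/THF, 0 °C to rt
Reagents that add atoms: dimethyl (1-diazo-2-oxopropyl)phosphonate (Ohira-Bestmann reagent), COP(=O)(OC)C(=[N+]=[N-])C(C)=O
Why: Ohira-Bestmann variant of the Seyferth-Gilbert homologation; methanolysis of the acetyl group releases the dimethyl (diazomethyl)phosphonate anion, which olefinates the aldehyde, and the diazoalkene loses N2 and rearranges by a 1,2-hydride shift to the terminal alkyne. The aldehyde is electron-poor and should react at 0 °C, and a sulfate diester is less electrophilic at sulfur than an aryl sulfonate, a group that usually tolerates carbonate in methanol at this temperature.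

Step 5
Reactants: 2 3,5-bis(benzyloxy)-2-iodophenol; 7 4-ethynyl-1,2-phenylene bis(neopentyl sulfate) (1.3 equiv); 8 carbon monoxide
Product: 11 5,7-bis(benzyloxy)-2-[3,4-bis(neopentyloxysulfonyloxy)phenyl]-4H-chromen-4-one, via ortho-hydroxyaryl ynone 9 (not isolated), via diethylamino enone 10 (not isolated)
Conditions: PdCl2(PPh3)2 (5 mol %), CO (10 bar), Et2NH, 80 °C
Reagents that add atoms: none
Why: PdCl2(PPh3)2 (divalent palladium) is reduced in the flask to zerovalent palladium, which inserts into the C–I bond of 2; CO insertion gives an aroylpalladium iodide, and amine-assisted alkynylation with 7 followed by reductive elimination gives ynone 9 (C4a–C4 and C4–C3). Diethylamine then adds in conjugate fashion to 9 to give enaminone 10, and the ortho-hydroxyl attacks C2 of 10 and expels the amine by addition–elimination, which forms O1–C2. The closest known reaction type is the palladium-catalysed carbonylative annulation of ortho-iodophenols with terminal alkynes in a secondary amine, which gives flavones. Ring C closes in a 6-endo mode (6-endo-trig on the enaminone, equivalent to 6-endo-dig on the ynone), and no stereocentre is formed. The step needs flavone over aurone: in enaminone 10 the carbon next to the carbonyl is nucleophilic, so oxygen can only attack C2 and the 5-exo closure is shut off. It also needs carbonylative over direct coupling: the electron-rich, doubly ortho-substituted arylpalladium should insert CO quickly, copper is left out, and CO pressure is kept up throughout. The aryl C–O bonds of the sulfate diesters are inert to triphenylphosphine-ligated palladium, and the neopentyl groups block attack of the amine at carbon.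

Step 6
Reactants: 11 5,7-bis(benzyloxy)-2-[3,4-bis(neopentyloxysulfonyloxy)phenyl]-4H-chromen-4-one
Product: 13 5,7-bis(benzyloxy)-3-hydroxy-2-[3,4-bis(neopentyloxysulfonyloxy)phenyl]-4H-chromen-4-one, via 2,3-epoxyflavanone 12 (not isolated)
Conditions: DMDO (acetone solution, 3 equiv), CH2Cl2, 0 °C to rt; concentrate; then p-TsOH·H2O (cat.), CH2Cl2, rt
Reagents that add atoms: dimethyldioxirane, CC1(C)OO1
Why: Epoxidation of the C2=C3 bond (an enol ether through O1) by the neutral electrophilic dioxirane should give the racemic cis-fused epoxide 12 without acid or base that could harm the sulfate diesters. The acid then opens the oxirane at C2, where the cation is stabilised by O1 and the aryl group, and loss of the C3 proton restores the pyranone as the 3-hydroxyflavone. The two stereocentres of 12 are destroyed in this step, so their configuration does not matter.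

Step 7
Reactants: 13 5,7-bis(benzyloxy)-3-hydroxy-2-[3,4-bis(neopentyloxysulfonyloxy)phenyl]-4H-chromen-4-one
Product: 14 3,5,7-trihydroxy-2-[3,4-bis(neopentyloxysulfonyloxy)phenyl]-4H-chromen-4-one
Conditions: H2 (1 atm), Pd/C (10 % Pd), THF/MeOH, rt
Reagents that add atoms: none
Why: Hydrogenolysis of the two aryl benzyl ethers on palladium; neopentyl aryl sulfate diesters and the tetrasubstituted, cross-conjugated C2=C3 bond are not expected to be reduced at 1 atm, and the reaction is stopped when hydrogen uptake ends.

Step 8
Reactants: 14 3,5,7-trihydroxy-2-[3,4-bis(neopentyloxysulfonyloxy)phenyl]-4H-chromen-4-one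
Product: 16 quercetin 3',4'-bis(hydrogen sulfate), via disodium bis-sulfate 15 (not isolated)
Conditions: NaN3 (5 equiv), DMF, 65 °C, Ar; concentrate, C18 plug (H2O, then MeOH/H2O) to wash out NaN3; then HCl (2.0 equiv, 0.1 M aq), 0 °C; C18 cartridge, lyophilise
Reagents that add atoms: none
Why: SN2 dealkylation of the sulfate diesters; azide, small and weakly basic, attacks the neopentyl CH2 and the aryl sulfate monoanion leaves, so the C–O bond and not the S–OAr bond is broken and the three free hydroxyls are untouched. After the excess azide is washed out, two equivalents of cold acid protonate 15 to the free bis(hydrogen sulfate).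

## Compound list

1 | 3,5-bis(benzyloxy)phenol | Oc1cc(OCc2ccccc2)cc(OCc2ccccc2)c1 | starting material
2 | 3,5-bis(benzyloxy)-2-iodophenol | Oc1cc(OCc2ccccc2)cc(OCc2ccccc2)c1I | intermediate
3 | neopentyl alcohol (2,2-dimethylpropan-1-ol) | CC(C)(C)CO | starting material
4 | neopentyl chlorosulfate (2,2-dimethylpropyl sulfurochloridate) | CC(C)(C)COS(=O)(=O)Cl | intermediate
5 | 3,4-dihydroxybenzaldehyde | O=Cc1ccc(O)c(O)c1 | starting material
6 | 4-formyl-1,2-phenylene bis(neopentyl sulfate) | O=Cc1ccc(OS(=O)(=O)OCC(C)(C)C)c(OS(=O)(=O)OCC(C)(C)C)c1 | intermediate
7 | 4-ethynyl-1,2-phenylene bis(neopentyl sulfate) | C#Cc1ccc(OS(=O)(=O)OCC(C)(C)C)c(OS(=O)(=O)OCC(C)(C)C)c1 | intermediate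
8 | carbon monoxide | [C-]#[O+] | starting material
9 | 1-[2,4-bis(benzyloxy)-6-hydroxyphenyl]-3-[3,4-bis(neopentyloxysulfonyloxy)phenyl]prop-2-yn-1-one | O=C(C#Cc1ccc(OS(=O)(=O)OCC(C)(C)C)c(OS(=O)(=O)OCC(C)(C)C)c1)c1c(O)cc(OCc2ccccc2)cc1OCc1ccccc1 | intermediate (not isolated)
10 | (E)-1-[2,4-bis(benzyloxy)-6-hydroxyphenyl]-3-(diethylamino)-3-[3,4-bis(neopentyloxysulfonyloxy)phenyl]prop-2-en-1-one | CCN(CC)/C(=C/C(=O)c1c(O)cc(OCc2ccccc2)cc1OCc1ccccc1)c1ccc(OS(=O)(=O)OCC(C)(C)C)c(OS(=O)(=O)OCC(C)(C)C)c1 | intermediate (not isolated)
11 | 5,7-bis(benzyloxy)-2-[3,4-bis(neopentyloxysulfonyloxy)phenyl]-4H-chromen-4-one (5,7-bis(benzyloxy)flavone 3',4'-bis(neopentyl sulfate)) | O=c1cc(-c2ccc(OS(=O)(=O)OCC(C)(C)C)c(OS(=O)(=O)OCC(C)(C)C)c2)oc2cc(OCc3ccccc3)cc(OCc3ccccc3)c12 | intermediate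
12 | 2,3-epoxy-5,7-bis(benzyloxy)flavanone 3',4'-bis(neopentyl sulfate) (racemic, oxirane cis-fused across C2–C3, one enantiomer drawn) | O=C1c2c(OCc3ccccc3)cc(OCc3ccccc3)cc2O[C@@]2(c3ccc(OS(=O)(=O)OCC(C)(C)C)c(OS(=O)(=O)OCC(C)(C)C)c3)O[C@@H]12 | intermediate (not isolated)
13 | 5,7-bis(benzyloxy)-3-hydroxy-2-[3,4-bis(neopentyloxysulfonyloxy)phenyl]-4H-chromen-4-one | O=c1c(O)c(-c2ccc(OS(=O)(=O)OCC(C)(C)C)c(OS(=O)(=O)OCC(C)(C)C)c2)oc2cc(OCc3ccccc3)cc(OCc3ccccc3)c12 | intermediate
14 | 3,5,7-trihydroxy-2-[3,4-bis(neopentyloxysulfonyloxy)phenyl]-4H-chromen-4-one | O=c1c(O)c(-c2ccc(OS(=O)(=O)OCC(C)(C)C)c(OS(=O)(=O)OCC(C)(C)C)c2)oc2cc(O)cc(O)c12 | intermediate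
15 | disodium quercetin 3',4'-bis(sulfate) | O=c1c(O)c(-c2ccc(OS(=O)(=O)[O-])c(OS(=O)(=O)[O-])c2)oc2cc(O)cc(O)c12.[Na+].[Na+] | intermediate (not isolated)
16 | quercetin 3',4'-bis(hydrogen sulfate) | O=c1c(O)c(-c2ccc(OS(=O)(=O)O)c(OS(=O)(=O)O)c2)oc2cc(O)cc(O)c12 | target

## Step count and risks

Total steps: 8. Longest linear sequence: 7 steps (3 → 4 → 6 → 7 → 11 → 13 → 14 → 16). The ring A branch (1 → 2) is one step and joins at step 5.

**Step 5 (key step).** Four processes may interfere. Direct coupling without CO insertion, followed by cyclisation to a 2-arylbenzofuran, may occur if CO insertion into the hindered arylpalladium is slow. The aroylpalladium may be intercepted by diethylamine to give an amide. The sulfate diesters may undergo slow aminolysis at sulfur in hot secondary amine. Partial 5-exo closure may occur if cyclisation outruns amine addition. The fallback separates the carbonylation from the ring closure and takes the free phenol and the secondary amine out of the palladium step. It sets out from 2. Acetylation (Ac2O, pyridine) should give 3,5-bis(benzyloxy)-2-iodophenyl acetate F1. Copper-free carbonylative Sonogashira coupling of F1 with 7 under 8 (PdCl2(PPh3)2, Et3N, THF, CO balloon, rt to 40 °C) should give the O-acetyl ynone F2, which is isolated. Diethylamine in EtOH at rt should then remove the acetate, form 10 and close the ring. The fallback comes back to the route at 11.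

**Step 1.** Positional selectivity may be lost through iodination at C4 (para to the hydroxyl), and a second iodination may occur because the ring stays activated. The fallback replaces electrophilic substitution by directed ortho-metalation and sets out from 1. Carbamoylation (NaH, ClCONEt2, THF) should give 3,5-bis(benzyloxy)phenyl N,N-diethylcarbamate F3. Lithiation with s-BuLi/TMEDA in THF at −78 °C is expected between the carbamate and the neighbouring benzyloxy group, where two directing groups cooperate. Quenching with I2 at −78 °C should give 3,5-bis(benzyloxy)-2-iodophenyl N,N-diethylcarbamate F4. Hydrolysis (KOH, EtOH/H2O, reflux) removes the carbamate, and the fallback comes back at 2.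

**Step 4.** The sulfate diesters may be lost by attack of methoxide at sulfur, most readily at the oxygen para to the formyl group, whose phenoxide is a good leaving group. The fallback brings in the alkyne by cross-coupling and avoids basic methanol. It sets out from 4 and commercial 4-bromocatechol F5. Bis-sulfation as in step 3 (NaH, THF/DMPU, then two equivalents of 4) should give 4-bromo-1,2-phenylene bis(neopentyl sulfate) F6. Sonogashira coupling of F6 with ethynyltrimethylsilane (PdCl2(PPh3)2, CuI, Et3N, THF, 60 °C) should give the silyl alkyne F7. Buffered protiodesilylation (TBAF, AcOH, THF, 0 °C) then gives the terminal alkyne, and the fallback comes back at 7.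

**Step 6.** Epoxidation of the C2=C3 bond may be incomplete, since the bond is deactivated by conjugation to C4=O and by the electron-poor ring B. The excess dioxirane may meanwhile oxidise the benzylic C–H bonds of the benzyl ethers. The epoxide may also open by hydration or ring contraction instead of proton loss. The fallback replaces electrophilic oxygen transfer by deprotonation at C3 and sets out from 11. LDA (LiN(iPr)2) in THF at −78 °C should lithiate C3, and B(OMe)3 should trap the anion as the dimethyl boronate F8. Oxidation with H2O2/AcOH at 0 °C then gives the flavonol, and the fallback comes back at 13. The low temperature and a small excess of base are meant to keep the amide away from the sulfate diesters.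

**Step 8.** Dealkylation at the hindered neopentyl carbon may stop at the mono-ester. The free flavonol may degrade in warm, slightly basic DMF if air is not excluded. The sulfate may hydrolyse during protonation and concentration. The fallback changes the order of unmasking and sets out from 13. NaN3 in DMF at 65 °C should give disodium 5,7-bis(benzyloxy)-3-hydroxyflavone 3',4'-bis(sulfate) F9. F9 is still protected on ring A against oxidation, and reversed-phase chromatography removes azide and DMF from it. Hydrogenolysis (H2, Pd/C, MeOH/H2O, rt) then gives the salt directly, and the fallback comes back at 15. Protonation to 16 follows as in step 8, or 15 is kept as the storage form.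

## Further compounds

F1 | step 5 | 3,5-bis(benzyloxy)-2-iodophenyl acetate | CC(=O)Oc1cc(OCc2ccccc2)cc(OCc2ccccc2)c1I
F2 | step 5 | 3,5-bis(benzyloxy)-2-{3-[3,4-bis(neopentyloxysulfonyloxy)phenyl]prop-2-ynoyl}phenyl acetate | CC(=O)Oc1cc(OCc2ccccc2)cc(OCc2ccccc2)c1C(=O)C#Cc1ccc(OS(=O)(=O)OCC(C)(C)C)c(OS(=O)(=O)OCC(C)(C)C)c1
F3 | step 1 | 3,5-bis(benzyloxy)phenyl N,N-diethylcarbamate | CCN(CC)C(=O)Oc1cc(OCc2ccccc2)cc(OCc2ccccc2)c1
F4 | step 1 | 3,5-bis(benzyloxy)-2-iodophenyl N,N-diethylcarbamate | CCN(CC)C(=O)Oc1cc(OCc2ccccc2)cc(OCc2ccccc2)c1I
F5 | step 4 | 4-bromocatechol (4-bromobenzene-1,2-diol) | Oc1ccc(Br)cc1O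
F6 | step 4 | 4-bromo-1,2-phenylene bis(neopentyl sulfate) | Brc1ccc(OS(=O)(=O)OCC(C)(C)C)c(OS(=O)(=O)OCC(C)(C)C)c1
F7 | step 4 | 4-[(trimethylsilyl)ethynyl]-1,2-phenylene bis(neopentyl sulfate) | C[Si](C)(C)C#Cc1ccc(OS(=O)(=O)OCC(C)(C)C)c(OS(=O)(=O)OCC(C)(C)C)c1
F8 | step 6 | dimethyl {5,7-bis(benzyloxy)-2-[3,4-bis(neopentyloxysulfonyloxy)phenyl]-4-oxo-4H-chromen-3-yl}boronate | COB(OC)c1c(-c2ccc(OS(=O)(=O)OCC(C)(C)C)c(OS(=O)(=O)OCC(C)(C)C)c2)oc2cc(OCc3ccccc3)cc(OCc3ccccc3)c2c1=O
F9 | step 8 | disodium 5,7-bis(benzyloxy)-3-hydroxyflavone 3',4'-bis(sulfate) | O=c1c(O)c(-c2ccc(OS(=O)(=O)[O-])c(OS(=O)(=O)[O-])c2)oc2cc(OCc3ccccc3)cc(OCc3ccccc3)c12.[Na+].[Na+]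
A1 | alternative 1 | 3-(benzyloxy)-2-(2,2-diphenyl-1,3-benzodioxol-5-yl)-5,7-dihydroxy-4H-chromen-4-one | O=c1c(OCc2ccccc2)c(-c2ccc3OC(c4ccccc4)(c4ccccc4)Oc3c2)oc2cc(O)cc(O)c12
A2 | alternative 1 | phloroglucinol (benzene-1,3,5-triol) | Oc1cc(O)cc(O)c1
A3 | alternative 1 | ethyl 2-(benzyloxy)-3-(2,2-diphenyl-1,3-benzodioxol-5-yl)-3-oxopropanoate (racemic) | CCOC(=O)C(OCc1ccccc1)C(=O)c1ccc2OC(c3ccccc3)(c3ccccc3)Oc2c1
A4 | alternative 2 | 5,7-bis(benzyloxy)-2-[3,4-bis(methoxymethoxy)phenyl]-4H-chromen-4-one | O=c1cc(-c2ccc(OCOC)c(OCOC)c2)oc2cc(OCc3ccccc3)cc(OCc3ccccc3)c12
A5 | alternative 2 | 3,5-bis(benzyloxy)-2-(trimethylsilyl)phenyl trifluoromethanesulfonate | C[Si](C)(C)c1c(OS(=O)(=O)C(F)(F)F)cc(OCc2ccccc2)cc1OCc1ccccc1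
A6 | alternative 2 | 3-[3,4-bis(methoxymethoxy)phenyl]prop-2-ynoic acid | OC(=O)C#Cc1ccc(OCOC)c(OCOC)c1
A7 | alternative 3 | 5,7-bis(benzyloxy)-2-(2,2-diphenyl-1,3-benzodioxol-5-yl)-4H-chromen-4-one | O=c1cc(-c2ccc3OC(c4ccccc4)(c4ccccc4)Oc3c2)oc2cc(OCc3ccccc3)cc(OCc3ccccc3)c12
A8 | alternative 3 | 2-hydroxy-4,6-bis(benzyloxy)benzaldehyde | O=Cc1c(O)cc(OCc2ccccc2)cc1OCc1ccccc1
A9 | alternative 3 | 2-[dimethyl(oxo)-λ6-sulfanylidene]-1-(2,2-diphenyl-1,3-benzodioxol-5-yl)ethan-1-one | CS(C)(=O)=CC(=O)c1ccc2OC(c3ccccc3)(c3ccccc3)Oc2c1
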